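**Numbering used throughout.** C1 is the aldehyde carbon, C2 its alkene neighbour (bearing CH3), C3–C5 the hydroxypropyl chain (C3 = CH2OH, C5 on the ring), C6–C11 the ring (C6 bears the chain, C7 the alkylidene, C10 the carbinol, C11 the quaternary carbon), C12–C23 the side chain outward from C11. The target is compound 35, (2Z,6R,10S,11S,14E,16E,18E).

## The problem

Compound 35 is a monocyclic C30 terpenoid whose cyclohexane (C6–C11) carries four appendages on four adjacent ring atoms: a 3-hydroxypropyl chain on C6, an exocyclic tetrasubstituted enal C7=C2(CH3)–C1HO, a methyl carbinol at C10, and on the quaternary C11 a methyl group and a C12–C23 chain ending in a conjugated (14E,16E,18E)-triene and an isolated trisubstituted alkene. The three stereocentres (6R,10S,11S) are contiguous and two are fully substituted. C6, the only one with a hydrogen, is the natural anchor: its substituent can send an electrophile to the opposite face of a C10=C11 enolate and, through the ring conformation it imposes, bias the approach of a nucleophile to a C10 ketone. The enal is the second problem: C1 must lie cis to C6 across C7=C2, and olefination of a hindered C7 ketone would have to tell C6 from C8 with nothing to guide it. The triene, the enal (its γ-hydrogen on C6 is epimerisable through the dienolate) and the tertiary alcohol (prone to elimination in acid) will not survive oxidative, strongly basic or acidic steps, so chain and aldehyde must come last. The enabling feature is topological: were C1 bonded to C3, the atoms C1, C2, C7, C6, C5, C4 and C3 would form a seven-membered ring in which C2=C7 is endocyclic and therefore fixed with C1 cis to C6. With a second alkene at C3=C4 this ring is a cyclohepta-1,4-diene, the product of a cis-divinylcyclopropane rearrangement that forms C5–C6, creates C6 from a cyclopropane of known configuration and leaves a C10=C11 enol ether for the other two centres. The hydroxypropyl terminus and the aldehyde carbon are then the two ends of a C1–C3 bond that is cut once it has done its work.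

## Retrosynthesis

**End game, no bond cut.** The aldehyde of 35 is traced to the allylic alcohol of triol 34, and 34 to its trisilyl ether 33. Only the C1 hydroxyl of 34 is allylic, so an oxidant for activated alcohols needs no protecting group and the finished enal never meets base. The forward steps must be neutral: fluoride desilylation, then allylic oxidation.

**C16=C17.** The triene of 33 is cut at its central alkene into enal 29 and phosphonate 31, which comes in one step from geranyl bromide 30. Cutting at C14=C15 or C18=C19 would mean a ketone olefination to a trisubstituted alkene without control of geometry. The central disubstituted alkene comes from an aldehyde and a stabilised allylic phosphonate anion, which favours E, and 31 brings the 18E alkene ready-made. Precursor 29 lacks ten carbons and three of the four chain alkenes. The forward step must be E-selective and must not scramble 14E or 18E.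

**C14=C15 and the C14 oxidation level.** Enal 29 is cut at C14=C15 into aldehyde 28 and a two-carbon formyl-stabilised ylide, a pairing that gives E-trisubstituted enals reliably. Aldehyde 28 comes from alcohol 27, and 27 by anti-Markovnikov hydration from the allyl group of 25. Allyl is the smallest C12–C14 unit that can be put on a quaternary carbon by enolate alkylation, and it is inert until needed. The hydroboration must take the monosubstituted alkene and leave the tetrasubstituted C2=C7 alone.

**Re-forming C1–C3.** Disilyl ether 25 is the protected form of diol 24, the reduction product of ester aldehyde 23. Joining the ester carbon C1 of 23 to its aldehyde carbon C3 gives α-ketol 22 and restores the seven-membered ring. Ketol 22 comes from ketone 20 by hydroxylation at C3, the only α-CH2. Ketone 20 comes from cross-conjugated dienone 19 by conjugate reduction of its disubstituted enone. Dienone 19 comes from the cyclohepta-1,4-diene 18, whose doubly allylic C1H2 is its most oxidisable position. This path is preferred to any olefination because the geometry of C2=C7 is never at issue while the ring exists. The price is four steps that only remove a bond.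

**C10–CH3 and C11–C12.** Silyl ether 18 comes from alcohol 17, 17 from ketone 16 by methyl addition, and 16 from silyl enol ether 14 through lithium enolate 15 and an allyl halide. Both cuts remove a substituent from a ring whose faces are told apart by the C6–C5 bond, held axial by the fused ring. Precursor 14 has a single stereocentre. The forward steps need regiospecific release of the C10=C11 enolate, alkylation anti to C5, and methyl addition from the carbonyl face away from C5.

**The key cut, C5–C6.** A retro-[3,3] shift of 14 breaks C5–C6, re-forms C2–C3 and gives the cis-dialkenylcyclopropane 13. Ring-closing metathesis or a stepwise annulation would need the tetrasubstituted alkene geometry and C6 to be set separately; here both follow from one cyclopropane. Precursor 13 has one ring fewer and its two stereocentres sit on a three-membered ring that a reagent can build. The forward step needs the cis arrangement, a boat transition state and clean transfer of configuration.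

**From 13 back to 9.** Siloxydiene 13 is the extended silyl dienol ether of enone 12; γ-deprotonation at C7 erases that centre. The vinyl group of 12 (C4=C5) comes from aldehyde 11 by methylenation, and 11 from cyclopropylmethanol 10. Removing the cyclopropane CH2 (C1) from 10 gives the Z-allylic alcohol 9. Methylene transfer is stereospecific, so cis follows from Z, and the free hydroxyl is the handle for a reagent-controlled enantioselective version. The forward steps need reagent control next to the racemic C7 centre, methylenation of the aldehyde but not the enone, and the linear rather than the cross-conjugated dienol ether.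

**C7–C2.** Enone 9 is the transposed enone of vinylogous ester 7, which is cut between C7 and C2 into vinylogous ester 5 and Z-iodoalkene 4. Iodoalkene 4 is the silyl ether of 3, made from but-2-yn-1-ol 1 by hydroxyl-directed hydroalumination–iodination. The α′-carbon of 5 is its kinetic enolisation site, and the transposition puts the new substituent γ to the carbonyl, where the dienol ether needs it. The coupling must keep the Z geometry and keep the alkene out of conjugation.

## Roads not taken

**Alternative 1:** The ring bond C10–C11 is cut. Forward, an open-chain precursor carrying C6, a ketal at C7, a tethered methyl ketone (C10) and an (E)-allylboronate whose γ-carbon is C11 cyclises by intramolecular allylboration to A1, with C10 and C11 set together relative to C6.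
- Merits: the two fully substituted centres arise in one closed, chair-like transition state; the carbinol arrives with its methyl group; the hydroxypropyl chain is present from the start; the vinyl group on C11 is a useful handle for the chain.
- Weak points: ketones are poor partners for allylboronates, and here a γ,γ-disubstituted boronate must form a bond between two congested carbons, probably under acid activation that the ketal may not tolerate. The precursor needs a geometrically pure trisubstituted allylboronate next to the C6 centre. Induction from C6 rests on a choice between two chairs.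
- Decisive gap: A1 still has a C7 ketone, so the (2Z)-enal must be made by olefination of a hindered ketone with no control element.
- Comparison: this road treats C10/C11 better than the chosen plan, which needs two substrate-controlled steps (one of them among its uncertain ones), and it needs no ring excision. The chosen plan sets against this a ring-enforced enal geometry and an absolute configuration drawn from a well-precedented cyclopropanation.

**Alternative 2:** C5–C6 and C11–C12 are cut and no ring is formed. A chiral phosphine complex of CuBr·SMe2 adds a 3-silyloxypropyl Grignard reagent to C6 of a 2-methylcyclohexenone whose C7 carbonyl is masked as a dioxolane, and the magnesium enolate is allylated at C11 to give A2.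
- Merits: three components in one flask, catalyst-controlled C6, trans C6/C11 from the ring, no sacrificial ring. It is clearly the shortest access to the substituted ring, by about six steps.
- Weak points: the β-carbon is neopentyl-like beside the ketal and the enone is α-methylated, both of which slow conjugate addition and make its enantioselectivity less secure. Magnesium enolates alkylate sluggishly at a carbon that becomes quaternary.
- Decisive gap: as in Alternative 1, A2 leaves a C7 ketone and the enal geometry is unsolved.
- Comparison: this road wins on step count and on catalytic asymmetric induction. The chosen plan offers the 2Z geometry by construction and a regiodefined C10=C11 enolate as a by-product of the key step. If a geometry-controlled olefination of such a ketone were in hand, this would be the better route.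

**Alternative 3:** C7–C8 and C2–CH3 are cut. Ni(cod)2 couples the β-carbon of a vinyl ketone (C8) with the alkyne carbon C7 of an open-chain ynone, and Me2Zn delivers methyl to C2, closing the six-membered ring and giving A3.
- Merits: syn addition across the alkyne writes the tetrasubstituted alkene with C1 cis to C6 as surely as a ring constraint does; ring closure and the enal methyl come in one step; the route is convergent and needs no excision.
- Weak points: C6 and the quaternary C11 must be set next to each other in an acyclic precursor, with no ring to help, and that precursor is long. A quaternary carbon beside the vinyl ketone and branching at the propargylic carbon slow the oxidative cyclisation. Six-membered rings form less readily than five in this manifold. Direct methyl transfer to the enone competes. The C10 methyl addition is still required.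
- Comparison: this road equals the chosen plan on enal geometry and is better on convergence. The chosen plan sets against this that every stereocentre arises on a ring template from one cyclopropane, and that its key step has close precedent.

Key step: step 9

## Remarks on the chemistry

- Assumption: compounds 7–12 are carried as mixtures of the two C7 epimers (7–9 racemic; 10–12 two diastereomers with one cyclopropane configuration). C7 becomes trigonal in 13, so the mixture converges.
- The cyclopropane descriptors change from (1S,2S) in 10 and 11 to (1R,2R) in 12 and 13 only because ligand priorities change; the spatial arrangement is the same.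
- In the bicyclic compounds 14–22 the annulene locants 9a, 1, 2, 4a, 5, 6, 7, 8, 9 correspond to C6, C11, C10, C7, C2, C1, C3, C4, C5.

## Route

Step 1
Reactants: 1 but-2-yn-1-ol
Product: 3 (2Z)-3-iodobut-2-en-1-ol, via cyclic alkenylalanate 2 (not isolated)
Conditions: NaAlH2(OCH2CH2OCH3)2, THF, 0 → 23 °C; then I2, THF, −78 → 0 °C
Reagents that add atoms: iodine, II
Why: Hydroxyl-directed trans-hydroalumination puts hydride on the proximal and aluminium on the distal alkyne carbon within a five-membered alanate, and iododealumination with retention gives the Z-iodoalkene (iodine cis to CH2OH).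

Step 2
Reactants: 3 (2Z)-3-iodobut-2-en-1-ol
Product: 4 tert-butyl{[(2Z)-3-iodobut-2-en-1-yl]oxy}dimethylsilane
Conditions: TBSCl, imidazole, CH2Cl2, 0 → 23 °C
Reagents that add atoms: tert-butyldimethylsilyl chloride, CC(C)(C)[Si](C)(C)Cl
Why: Standard silylation of a primary alcohol; the ether masks the hydroxyl, which would otherwise be oxidised at palladium in the next step.

Step 3
Reactants: 5 3-ethoxy-2-methylcyclohex-2-en-1-one; 4 tert-butyl{[(2Z)-3-iodobut-2-en-1-yl]oxy}dimethylsilane
Product: 7 6-[(2Z)-4-{[tert-butyl(dimethyl)silyl]oxy}but-2-en-2-yl]-3-ethoxy-2-methylcyclohex-2-en-1-one (racemic), via lithium dienolate 6 (not isolated)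
Conditions: LiN(SiMe3)2, THF, −78 → 0 °C; then 4, Pd2(dba)3 (cat.), P(t-Bu)3 (cat.), 23 → 50 °C; AcOH, −78 °C
Reagents that add atoms: none
Why: Palladium-catalysed α-alkenylation of a ketone enolate: zerovalent palladium inserts into the C–I bond with retention, the kinetic α′-enolate transmetalates and reductive elimination forms C7–C2 with the Z geometry intact; the cold acetic acid quench protonates the product dienolate at its α-carbon so the alkene stays out of conjugation, and the new C7 centre is racemic and later erased.

Step 4
Reactants: 7 6-[(2Z)-4-{[tert-butyl(dimethyl)silyl]oxy}but-2-en-2-yl]-3-ethoxy-2-methylcyclohex-2-en-1-one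
Product: 9 4-[(2Z)-4-hydroxybut-2-en-2-yl]-2-methylcyclohex-2-en-1-one (racemic), via allylic alcohol 8 (not isolated)
Conditions: LiAlH4, Et2O, 0 °C; then 1 M HCl, THF, 0 → 23 °C
Reagents that add atoms: water, O
Why: Stork–Danheiser transposition: 1,2-reduction of the vinylogous ester, then acid-induced loss of water and hydrolysis of the enol ether give the transposed enone with the side chain γ to the carbonyl; the same dilute acid removes the silyl ether and is kept short and cold so the free hydroxyl does not add to the enone.

Step 5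
Reactants: 9 4-[(2Z)-4-hydroxybut-2-en-2-yl]-2-methylcyclohex-2-en-1-one
Product: 10 4-[(1S,2S)-2-(hydroxymethyl)-1-methylcyclopropyl]-2-methylcyclohex-2-en-1-one (both C4 epimers)
Conditions: Et2Zn, CH2I2, DME, CH2Cl2, −10 °C [Zn(CH2I)2·DME]; (4R,5R)-2-butyl-N,N,N′,N′-tetramethyl-1,3,2-dioxaborolane-4,5-dicarboxamide, then 9, −10 → 23 °C
Reagents that add atoms: diiodomethane, ICI
Why: Dioxaborolane-controlled asymmetric Simmons–Smith cyclopropanation: the zinc alkoxide bound to the chiral boronate directs Zn(CH2I)2 to one alkene face, syn-stereospecific transfer turns the Z-alkene into the cis-cyclopropane, and the (4R,5R) ligand is the one whose established facial preference for allylic alcohols leads to the (1S,2S) product; the enone alkene is too electron-poor to react.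

Step 6
Reactants: 10 4-[(1S,2S)-2-(hydroxymethyl)-1-methylcyclopropyl]-2-methylcyclohex-2-en-1-one
Product: 11 (1S,2S)-2-methyl-2-(3-methyl-4-oxocyclohex-2-en-1-yl)cyclopropane-1-carbaldehyde (both epimers at the ring CH)
Conditions: Dess–Martin periodinane, NaHCO3, CH2Cl2, 0 → 23 °C
Reagents that add atoms: none
Why: Dess–Martin oxidation under buffered, near-neutral conditions gives the cyclopropanecarbaldehyde without epimerising its α-carbon, which has little thermodynamic drive to invert because either face bears a substituent on the neighbouring quaternary carbon.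

Step 7
Reactants: 11 (1S,2S)-2-methyl-2-(3-methyl-4-oxocyclohex-2-en-1-yl)cyclopropane-1-carbaldehyde
Product: 12 4-[(1R,2R)-2-ethenyl-1-methylcyclopropyl]-2-methylcyclohex-2-en-1-one (both C4 epimers)
Conditions: Ph3PCH3Br, KN(SiMe3)2, THF, 0 °C; then 11, −78 → 0 °C
Reagents that add atoms: methyltriphenylphosphonium bromide, [Br-].C[P+](c1ccccc1)(c1ccccc1)c1ccccc1
Why: Wittig methylenation; at low temperature and with a slight excess of ylide the aldehyde reacts far faster than the α-substituted conjugated ketone, and any transient γ-deprotonation of the enone is harmless because both enone isomers lead to the same dienol ether.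

Step 8
Reactants: 12 4-[(1R,2R)-2-ethenyl-1-methylcyclopropyl]-2-methylcyclohex-2-en-1-one
Product: 13 tert-butyl({4-[(1R,2R)-2-ethenyl-1-methylcyclopropyl]-2-methylcyclohexa-1,3-dien-1-yl}oxy)dimethylsilane
Conditions: TBSOTf, Et3N, CH2Cl2, −20 → 0 °C; cold pentane, filtration through basic Al2O3; used at once
Reagents that add atoms: tert-butyldimethylsilyl trifluoromethanesulfonate, CC(C)(C)[Si](C)(C)OS(=O)(=O)C(F)(F)F
Why: Soft enolisation: O-silylation gives a silyloxyallyl cation that the amine deprotonates reversibly, so the linear, more substituted 2-silyloxy-1,3-diene (loss of the C7 hydrogen, conjugation with the cyclopropane) should prevail over the cross-conjugated isomer, as in the thermodynamic dienol silylation of γ-substituted cyclohexenones; the C7 epimers converge.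

Step 9
Reactants: 13 tert-butyl({4-[(1R,2R)-2-ethenyl-1-methylcyclopropyl]-2-methylcyclohexa-1,3-dien-1-yl}oxy)dimethylsilane
Product: 14 tert-butyl{[(9aR)-1,5-dimethyl-3,4,6,9-tetrahydro-9aH-benzo[7]annulen-2-yl]oxy}dimethylsilane
Conditions: C6H6 (degassed, trace Et3N), 70 °C
Reagents that add atoms: none
Why: Concerted [3,3]-sigmatropic (Cope) shift of a cis-1,2-dialkenylcyclopropane: C5 bonds to C6 while the cyclopropane bond C2–C3 breaks, C2=C7 and C3=C4 appear and the silyl enol ether C10=C11 is carried through untouched, with release of three-ring strain making the step irreversible. The closest known reaction type is the thermal divinylcyclopropane–cycloheptadiene rearrangement of cis-2-vinylcyclopropyl silyloxydienes. The seven-membered ring (C1, C2, C7, C6, C5, C4, C3) closes pericyclically through a boat-shaped six-centre transition state with both alkenyl groups folded under the three-membered ring; only this geometry gives two cis ring alkenes, so C2=C7 forms with C1 cis to C6 by necessity. The new stereocentre C6 is controlled by the cyclopropane: the shift is suprafacial on both alkenes, C5 can reach only the face of C6 turned toward it in the boat, and the (1R,2R) configuration of 13 is transferred to (9aR) in 14 while C2 and C3 become trigonal. The step needs the two alkenyl groups cis, which the Z-alkene of 9 and the stereospecific methylene transfer of step 5 secure. It also needs a small inward substituent on C6, and because C6=C7 is a ring alkene that substituent is hydrogen (C11 is trans to the cyclopropane). No alkyl hydrogen sits cis to either alkenyl group, so the homodienyl 1,5-hydrogen shift has no substrate, and the mild temperature keeps homolytic opening of the cyclopropane, the only path that could erode the transfer of chirality, out of reach.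

Step 10
Reactants: 14 tert-butyl{[(9aR)-1,5-dimethyl-3,4,6,9-tetrahydro-9aH-benzo[7]annulen-2-yl]oxy}dimethylsilane
Product: 16 (1S,9aR)-1,5-dimethyl-1-(prop-2-en-1-yl)-1,3,4,6,9,9a-hexahydro-2H-benzo[7]annulen-2-one, via lithium enolate 15 (not isolated)
Conditions: MeLi, THF, 0 → 23 °C; then CH2=CHCH2I, DMPU, −78 → 0 °C
Reagents that add atoms: 3-iodoprop-1-ene, C=CCI
Why: Methyllithium attacks silicon and releases the tetrasubstituted lithium enolate regiospecifically (no proton source, no equilibration toward C9); C-allylation then occurs by chair-like axial attack on C11 anti to the pseudoaxial C6–C5 bond, placing the allyl group trans to C5 (11S).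

Step 11
Reactants: 16 (1S,9aR)-1,5-dimethyl-1-(prop-2-en-1-yl)-1,3,4,6,9,9a-hexahydro-2H-benzo[7]annulen-2-one
Product: 17 (1S,2S,9aR)-1,2,5-trimethyl-1-(prop-2-en-1-yl)-2,3,4,6,9,9a-hexahydro-1H-benzo[7]annulen-2-ol
Conditions: CeCl3 (anhydrous), MeLi, THF, −78 °C [CH3CeCl2]; then 16, −78 °C
Reagents that add atoms: methyllithium, [Li]C
Why: 1,2-Addition of the weakly basic CH3CeCl2 to a hindered, enolisable ketone; the fused cycloheptadiene holds C5 axial on the cyclohexanone (avoiding allylic strain with C1 across C7=C2) and so blocks axial approach syn to C5, so methyl should enter along the equatorial trajectory and give the axial 10S alcohol with hydroxyl cis to C5 and to the C11 methyl.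

Step 12
Reactants: 17 (1S,2S,9aR)-1,2,5-trimethyl-1-(prop-2-en-1-yl)-2,3,4,6,9,9a-hexahydro-1H-benzo[7]annulen-2-ol
Product: 18 triethyl{[(1S,2S,9aR)-1,2,5-trimethyl-1-(prop-2-en-1-yl)-2,3,4,6,9,9a-hexahydro-1H-benzo[7]annulen-2-yl]oxy}silane
Conditions: Et3SiOTf, 2,6-lutidine, CH2Cl2, −78 → 0 °C
Reagents that add atoms: triethylsilyl trifluoromethanesulfonate, CC[Si](CC)(CC)OS(=O)(=O)C(F)(F)F
Why: Silyl triflate silylation of a tertiary alcohol; the ether stops the axial hydroxyl, which lies 1,3 to C5, from adding to C4 of the dienone in 19 and from adding to the enal of 29, and it simplifies the enolate chemistry of step 15.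

Step 13
Reactants: 18 triethyl{[(1S,2S,9aR)-1,2,5-trimethyl-1-(prop-2-en-1-yl)-2,3,4,6,9,9a-hexahydro-1H-benzo[7]annulen-2-yl]oxy}silane
Product: 19 (1S,2S,9aR)-1,2,5-trimethyl-1-(prop-2-en-1-yl)-2-[(triethylsilyl)oxy]-1,2,3,4,9,9a-hexahydro-6H-benzo[7]annulen-6-one
Conditions: (C5H5NH)2Cr2O7 (mediator), t-BuOOH, Celite, C6H6, 10 → 23 °C
Reagents that add atoms: tert-butyl hydroperoxide, CC(C)(C)OO
Why: Allylic oxidation of a doubly allylic methylene to a cross-conjugated dienone, as known for 1,4-cyclohexadienes with dichromate and tert-butyl hydroperoxide; the C1–H bonds, flanked by C2=C7 and C3=C4, are the weakest in the molecule, while the allyl CH2 and the singly allylic ring positions react much more slowly.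

Step 14
Reactants: 19 (1S,2S,9aR)-1,2,5-trimethyl-1-(prop-2-en-1-yl)-2-[(triethylsilyl)oxy]-1,2,3,4,9,9a-hexahydro-6H-benzo[7]annulen-6-one
Product: 20 (1S,2S,9aR)-1,2,5-trimethyl-1-(prop-2-en-1-yl)-2-[(triethylsilyl)oxy]-1,2,3,4,7,8,9,9a-octahydro-6H-benzo[7]annulen-6-one
Conditions: [(Ph3P)CuH]6, C6H6, H2O (2 equiv), 23 °C
Reagents that add atoms: none
Why: Conjugate reduction with the hexameric copper hydride: hydride goes to C4 of the β-monosubstituted enone, the fully substituted C2=C7 enone is too hindered to react, the isolated allyl alkene is inert, and water protonates the copper enolate at C3.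

Step 15
Reactants: 20 (1S,2S,9aR)-1,2,5-trimethyl-1-(prop-2-en-1-yl)-2-[(triethylsilyl)oxy]-1,2,3,4,7,8,9,9a-octahydro-6H-benzo[7]annulen-6-one
Product: 22 (1S,2S,9aR)-7-hydroxy-1,2,5-trimethyl-1-(prop-2-en-1-yl)-2-[(triethylsilyl)oxy]-1,2,3,4,7,8,9,9a-octahydro-6H-benzo[7]annulen-6-one (both epimers at the carbinol carbon), via potassium enolate 21 (not isolated)
Conditions: KN(SiMe3)2, THF, −78 °C; then 2-(benzenesulfonyl)-3-phenyloxaziridine, −78 °C; NH4Cl (aq)
Reagents that add atoms: 2-(benzenesulfonyl)-3-phenyloxaziridine, O=S(=O)(c1ccccc1)N1OC1c1ccccc1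
Why: Kinetic enolisation can only go toward C3 (C2 is trigonal, and γ-deprotonation is slow at −78 °C), and electrophilic hydroxylation of the enolate by the N-sulfonyloxaziridine gives the α-ketol; the configuration of the new carbinol is irrelevant because C3 becomes an aldehyde.

Step 16
Reactants: 22 (1S,2S,9aR)-7-hydroxy-1,2,5-trimethyl-1-(prop-2-en-1-yl)-2-[(triethylsilyl)oxy]-1,2,3,4,7,8,9,9a-octahydro-6H-benzo[7]annulen-6-one
Product: 23 methyl (2Z)-2-[(2R,3S,4S)-3,4-dimethyl-2-(3-oxopropyl)-3-(prop-2-en-1-yl)-4-[(triethylsilyl)oxy]cyclohexylidene]propanoate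
Conditions: Pb(OAc)4, MeOH–C6H6 (1:1), 0 °C
Reagents that add atoms: methanol, CO
Why: Oxidative cleavage of an α-ketol: methanol adds to the C1 carbonyl, the hemiketal and the C3 hydroxyl form a cyclic lead ester, and its fragmentation cuts C1–C3 to give the methyl ester at C1 and the aldehyde at C3; the 2Z geometry is simply that of the former ring alkene.

Step 17
Reactants: 23 methyl (2Z)-2-[(2R,3S,4S)-3,4-dimethyl-2-(3-oxopropyl)-3-(prop-2-en-1-yl)-4-[(triethylsilyl)oxy]cyclohexylidene]propanoate
Product: 24 (2Z)-2-[(2R,3S,4S)-2-(3-hydroxypropyl)-3,4-dimethyl-3-(prop-2-en-1-yl)-4-[(triethylsilyl)oxy]cyclohexylidene]propan-1-ol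
Conditions: i-Bu2AlH, CH2Cl2, −78 → 0 °C; KNaC4H4O6 (aq)
Reagents that add atoms: none
Why: The aluminium hydride reduces the aldehyde and, by 1,2-addition only, the hindered conjugated ester, giving the primary and the allylic alcohol without touching either alkene.

Step 18
Reactants: 24 (2Z)-2-[(2R,3S,4S)-2-(3-hydroxypropyl)-3,4-dimethyl-3-(prop-2-en-1-yl)-4-[(triethylsilyl)oxy]cyclohexylidene]propan-1-ol
Product: 25 tert-butyl{[(2Z)-2-{(2R,3S,4S)-2-[3-(tert-butyldimethylsilyloxy)propyl]-3,4-dimethyl-3-(prop-2-en-1-yl)-4-(triethylsilyloxy)cyclohexylidene}propyl]oxy}dimethylsilane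
Conditions: TBSCl, imidazole, DMF, 23 °C
Reagents that add atoms: tert-butyldimethylsilyl chloride, CC(C)(C)[Si](C)(C)Cl
Why: Silylation of both primary hydroxyls, so that the alcohol made at C14 in the next step is the only free one.

Step 19
Reactants: 25 tert-butyl{[(2Z)-2-{(2R,3S,4S)-2-[3-(tert-butyldimethylsilyloxy)propyl]-3,4-dimethyl-3-(prop-2-en-1-yl)-4-(triethylsilyloxy)cyclohexylidene}propyl]oxy}dimethylsilane
Product: 27 tert-butyl{[(2Z)-2-{(2R,3S,4S)-2-[3-(tert-butyldimethylsilyloxy)propyl]-3-(3-hydroxypropyl)-3,4-dimethyl-4-(triethylsilyloxy)cyclohexylidene}propyl]oxy}dimethylsilane, via alkylborane 26 (not isolated)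
Conditions: 9-BBN, THF, 0 → 23 °C; then NaOH (aq), H2O2, 0 °C
Reagents that add atoms: hydrogen peroxide, OO
Why: Anti-Markovnikov hydroboration–oxidation; the bulky dialkylborane adds only to the monosubstituted alkene, with boron on C14, and leaves the tetrasubstituted C2=C7 untouched.

Step 20
Reactants: 27 tert-butyl{[(2Z)-2-{(2R,3S,4S)-2-[3-(tert-butyldimethylsilyloxy)propyl]-3-(3-hydroxypropyl)-3,4-dimethyl-4-(triethylsilyloxy)cyclohexylidene}propyl]oxy}dimethylsilane
Product: 28 tert-butyl{[(2Z)-2-{(2R,3S,4S)-2-[3-(tert-butyldimethylsilyloxy)propyl]-3,4-dimethyl-3-(3-oxopropyl)-4-(triethylsilyloxy)cyclohexylidene}propyl]oxy}dimethylsilane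
Conditions: Dess–Martin periodinane, NaHCO3, CH2Cl2, 0 → 23 °C
Reagents that add atoms: none
Why: Dess–Martin oxidation of the only free alcohol to the C14 aldehyde; the buffer protects the silyl ethers from the acetic acid released.

Step 21
Reactants: 28 tert-butyl{[(2Z)-2-{(2R,3S,4S)-2-[3-(tert-butyldimethylsilyloxy)propyl]-3,4-dimethyl-3-(3-oxopropyl)-4-(triethylsilyloxy)cyclohexylidene}propyl]oxy}dimethylsilane
Product: 29 tert-butyl{[(2Z)-2-{(2R,3S,4S)-2-[3-(tert-butyldimethylsilyloxy)propyl]-3,4-dimethyl-3-[(3E)-4-methyl-5-oxopent-3-en-1-yl]-4-(triethylsilyloxy)cyclohexylidene}propyl]oxy}dimethylsilane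
Conditions: Ph3P=C(CH3)CHO, C6H6, 80 °C
Reagents that add atoms: 2-(triphenyl-λ5-phosphanylidene)propanal, CC(C=O)=P(c1ccccc1)(c1ccccc1)c1ccccc1
Why: Wittig reaction of a formyl-stabilised ylide with an unhindered aliphatic aldehyde; reversible betaine formation gives the E-trisubstituted enal (14E), and the product enal is too deactivated to react again at a useful rate.

Step 22
Reactants: 30 (2E)-1-bromo-3,7-dimethylocta-2,6-diene
Product: 31 diethyl [(2E)-3,7-dimethylocta-2,6-dien-1-yl]phosphonate
Conditions: P(OEt)3, neat, 120 °C
Reagents that add atoms: triethyl phosphite, CCOP(OCC)OCC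
Why: Michaelis–Arbuzov reaction of a primary allylic bromide; substitution at the primary carbon keeps the 2E alkene.

Step 23
Reactants: 29 tert-butyl{[(2Z)-2-{(2R,3S,4S)-2-[3-(tert-butyldimethylsilyloxy)propyl]-3,4-dimethyl-3-[(3E)-4-methyl-5-oxopent-3-en-1-yl]-4-(triethylsilyloxy)cyclohexylidene}propyl]oxy}dimethylsilane; 31 diethyl [(2E)-3,7-dimethylocta-2,6-dien-1-yl]phosphonate
Product: 33 tert-butyl{[(2Z)-2-{(2R,3S,4S)-2-[3-(tert-butyldimethylsilyloxy)propyl]-3,4-dimethyl-4-(triethylsilyloxy)-3-[(3E,5E,7E)-4,8,12-trimethyltrideca-3,5,7,11-tetraen-1-yl]cyclohexylidene}propyl]oxy}dimethylsilane, via lithiated phosphonate 32 (not isolated)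
Conditions: 31, n-BuLi, THF, −78 °C; then 29, −78 → 23 °C
Reagents that add atoms: none
Why: Horner–Wadsworth–Emmons olefination with an allylic phosphonate anion, which adds through its α-carbon to the enal and eliminates phosphate from the equilibrated adduct to give the E-disubstituted alkene (16E), as in polyene chain extensions of this kind; the 14E and 18E alkenes are carried through.

Step 24
Reactants: 33 tert-butyl{[(2Z)-2-{(2R,3S,4S)-2-[3-(tert-butyldimethylsilyloxy)propyl]-3,4-dimethyl-4-(triethylsilyloxy)-3-[(3E,5E,7E)-4,8,12-trimethyltrideca-3,5,7,11-tetraen-1-yl]cyclohexylidene}propyl]oxy}dimethylsilane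
Product: 34 (2Z)-2-[(2R,3S,4S)-4-hydroxy-2-(3-hydroxypropyl)-3,4-dimethyl-3-[(3E,5E,7E)-4,8,12-trimethyltrideca-3,5,7,11-tetraen-1-yl]cyclohexylidene]propan-1-ol
Conditions: Bu4NF, THF, 23 → 45 °C
Reagents that add atoms: none
Why: Fluoride cleaves the two primary silyl ethers quickly and the tertiary triethylsilyl ether on gentle warming; no aldehyde is present yet, so the basic fluoride cannot epimerise C6.

Step 25
Reactants: 34 (2Z)-2-[(2R,3S,4S)-4-hydroxy-2-(3-hydroxypropyl)-3,4-dimethyl-3-[(3E,5E,7E)-4,8,12-trimethyltrideca-3,5,7,11-tetraen-1-yl]cyclohexylidene]propan-1-ol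
Product: 35 (2Z)-2-[(2R,3S,4S)-4-hydroxy-2-(3-hydroxypropyl)-3,4-dimethyl-3-[(3E,5E,7E)-4,8,12-trimethyltrideca-3,5,7,11-tetraen-1-yl]cyclohexylidene]propanal
Conditions: MnO2 (activated), CH2Cl2, 23 °C
Reagents that add atoms: none
Why: Heterogeneous MnO2 oxidises only the allylic C1 alcohol; the saturated primary and the tertiary alcohol do not react, and the neutral surface reaction leaves the triene, the 2Z geometry and C6 unchanged.

## Compound list

1 | but-2-yn-1-ol | CC#CCO | starting material
2 | sodium 2,2-bis(2-methoxyethoxy)-3-methyl-2,5-dihydro-1,2-oxaluminol-2-uide (cyclic alkenylalanate) | CC1=CCO[Al-]1(OCCOC)OCCOC.[Na+] | intermediate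
3 | (2Z)-3-iodobut-2-en-1-ol | C/C(I)=C/CO | intermediate
4 | tert-butyl{[(2Z)-3-iodobut-2-en-1-yl]oxy}dimethylsilane | C/C(I)=C/CO[Si](C)(C)C(C)(C)C | intermediate
5 | 3-ethoxy-2-methylcyclohex-2-en-1-one | CCOC1=C(C)C(=O)CCC1 | starting material
6 | lithium 5-ethoxy-6-methylcyclohexa-1,5-dien-1-olate | [Li]OC1=CCCC(OCC)=C1C | intermediate
7 | 6-[(2Z)-4-{[tert-butyl(dimethyl)silyl]oxy}but-2-en-2-yl]-3-ethoxy-2-methylcyclohex-2-en-1-one (racemic) | CCOC1=C(C)C(=O)C(CC1)/C(C)=C\CO[Si](C)(C)C(C)(C)C | intermediate
8 | 6-[(2Z)-4-{[tert-butyl(dimethyl)silyl]oxy}but-2-en-2-yl]-3-ethoxy-2-methylcyclohex-2-en-1-ol (stereoisomer mixture) | CCOC1=C(C)C(O)C(CC1)/C(C)=C\CO[Si](C)(C)C(C)(C)C | intermediate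
9 | 4-[(2Z)-4-hydroxybut-2-en-2-yl]-2-methylcyclohex-2-en-1-one (racemic) | CC1=CC(CCC1=O)/C(C)=C\CO | intermediate
10 | 4-[(1S,2S)-2-(hydroxymethyl)-1-methylcyclopropyl]-2-methylcyclohex-2-en-1-one (both C4 epimers) | CC1=CC(CCC1=O)[C@]2(C)C[C@@H]2CO | intermediate
11 | (1S,2S)-2-methyl-2-(3-methyl-4-oxocyclohex-2-en-1-yl)cyclopropane-1-carbaldehyde (both epimers at the ring CH) | CC1=CC(CCC1=O)[C@]2(C)C[C@@H]2C=O | intermediate
12 | 4-[(1R,2R)-2-ethenyl-1-methylcyclopropyl]-2-methylcyclohex-2-en-1-one (both C4 epimers) | CC1=CC(CCC1=O)[C@]2(C)C[C@@H]2C=C | intermediate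
13 | tert-butyl({4-[(1R,2R)-2-ethenyl-1-methylcyclopropyl]-2-methylcyclohexa-1,3-dien-1-yl}oxy)dimethylsilane | CC1=C(O[Si](C)(C)C(C)(C)C)CCC(=C1)[C@]2(C)C[C@@H]2C=C | intermediate
14 | tert-butyl{[(9aR)-1,5-dimethyl-3,4,6,9-tetrahydro-9aH-benzo[7]annulen-2-yl]oxy}dimethylsilane | CC1=C(O[Si](C)(C)C(C)(C)C)CCC2=C(C)CC=CC[C@@H]12 | intermediate
15 | lithium (9aR)-1,5-dimethyl-3,4,6,9-tetrahydro-9aH-benzo[7]annulen-2-olate | CC1=C(O[Li])CCC2=C(C)CC=CC[C@@H]12 | intermediate
16 | (1S,9aR)-1,5-dimethyl-1-(prop-2-en-1-yl)-1,3,4,6,9,9a-hexahydro-2H-benzo[7]annulen-2-one | C=CC[C@@]1(C)[C@@H]2CC=CCC(C)=C2CCC1=O | intermediate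
17 | (1S,2S,9aR)-1,2,5-trimethyl-1-(prop-2-en-1-yl)-2,3,4,6,9,9a-hexahydro-1H-benzo[7]annulen-2-ol | C=CC[C@@]1(C)[C@@H]2CC=CCC(C)=C2CC[C@]1(C)O | intermediate
18 | triethyl{[(1S,2S,9aR)-1,2,5-trimethyl-1-(prop-2-en-1-yl)-2,3,4,6,9,9a-hexahydro-1H-benzo[7]annulen-2-yl]oxy}silane | C=CC[C@@]1(C)[C@@H]2CC=CCC(C)=C2CC[C@]1(C)O[Si](CC)(CC)CC | intermediate
19 | (1S,2S,9aR)-1,2,5-trimethyl-1-(prop-2-en-1-yl)-2-[(triethylsilyl)oxy]-1,2,3,4,9,9a-hexahydro-6H-benzo[7]annulen-6-one | C=CC[C@@]1(C)[C@@H]2CC=CC(=O)C(C)=C2CC[C@]1(C)O[Si](CC)(CC)CC | intermediate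
20 | (1S,2S,9aR)-1,2,5-trimethyl-1-(prop-2-en-1-yl)-2-[(triethylsilyl)oxy]-1,2,3,4,7,8,9,9a-octahydro-6H-benzo[7]annulen-6-one | C=CC[C@@]1(C)[C@@H]2CCCC(=O)C(C)=C2CC[C@]1(C)O[Si](CC)(CC)CC | intermediate
21 | potassium (1S,2S,9aR)-1,2,5-trimethyl-1-(prop-2-en-1-yl)-2-[(triethylsilyl)oxy]-2,3,4,8,9,9a-hexahydro-1H-benzo[7]annulen-6-olate | C=CC[C@@]1(C)[C@@H]2CCC=C(O[K])C(C)=C2CC[C@]1(C)O[Si](CC)(CC)CC | intermediate
22 | (1S,2S,9aR)-7-hydroxy-1,2,5-trimethyl-1-(prop-2-en-1-yl)-2-[(triethylsilyl)oxy]-1,2,3,4,7,8,9,9a-octahydro-6H-benzo[7]annulen-6-one (both epimers at the carbinol carbon) | C=CC[C@@]1(C)[C@@H]2CCC(O)C(=O)C(C)=C2CC[C@]1(C)O[Si](CC)(CC)CC | intermediate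
23 | methyl (2Z)-2-[(2R,3S,4S)-3,4-dimethyl-2-(3-oxopropyl)-3-(prop-2-en-1-yl)-4-[(triethylsilyl)oxy]cyclohexylidene]propanoate | C=CC[C@@]1(C)[C@H](CCC=O)/C(=C(/C)C(=O)OC)CC[C@]1(C)O[Si](CC)(CC)CC | intermediate
24 | (2Z)-2-[(2R,3S,4S)-2-(3-hydroxypropyl)-3,4-dimethyl-3-(prop-2-en-1-yl)-4-[(triethylsilyl)oxy]cyclohexylidene]propan-1-ol | C=CC[C@@]1(C)[C@H](CCCO)/C(=C(/C)CO)CC[C@]1(C)O[Si](CC)(CC)CC | intermediate
25 | tert-butyl{[(2Z)-2-{(2R,3S,4S)-2-[3-(tert-butyldimethylsilyloxy)propyl]-3,4-dimethyl-3-(prop-2-en-1-yl)-4-(triethylsilyloxy)cyclohexylidene}propyl]oxy}dimethylsilane | C=CC[C@@]1(C)[C@H](CCCO[Si](C)(C)C(C)(C)C)/C(=C(/C)CO[Si](C)(C)C(C)(C)C)CC[C@]1(C)O[Si](CC)(CC)CC | intermediate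
26 | B-alkyl-9-borabicyclo[3.3.1]nonane from 25: boron on the terminal carbon (C14) of the former allyl group; all other centres as in 25 | C1CCC2CCCC1B2CCC[C@@]3(C)[C@H](CCCO[Si](C)(C)C(C)(C)C)/C(=C(/C)CO[Si](C)(C)C(C)(C)C)CC[C@]3(C)O[Si](CC)(CC)CC | intermediate
27 | tert-butyl{[(2Z)-2-{(2R,3S,4S)-2-[3-(tert-butyldimethylsilyloxy)propyl]-3-(3-hydroxypropyl)-3,4-dimethyl-4-(triethylsilyloxy)cyclohexylidene}propyl]oxy}dimethylsilane | OCCC[C@@]1(C)[C@H](CCCO[Si](C)(C)C(C)(C)C)/C(=C(/C)CO[Si](C)(C)C(C)(C)C)CC[C@]1(C)O[Si](CC)(CC)CC | intermediate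
28 | tert-butyl{[(2Z)-2-{(2R,3S,4S)-2-[3-(tert-butyldimethylsilyloxy)propyl]-3,4-dimethyl-3-(3-oxopropyl)-4-(triethylsilyloxy)cyclohexylidene}propyl]oxy}dimethylsilane | O=CCC[C@@]1(C)[C@H](CCCO[Si](C)(C)C(C)(C)C)/C(=C(/C)CO[Si](C)(C)C(C)(C)C)CC[C@]1(C)O[Si](CC)(CC)CC | intermediate
29 | tert-butyl{[(2Z)-2-{(2R,3S,4S)-2-[3-(tert-butyldimethylsilyloxy)propyl]-3,4-dimethyl-3-[(3E)-4-methyl-5-oxopent-3-en-1-yl]-4-(triethylsilyloxy)cyclohexylidene}propyl]oxy}dimethylsilane | O=C/C(C)=C/CC[C@@]1(C)[C@H](CCCO[Si](C)(C)C(C)(C)C)/C(=C(/C)CO[Si](C)(C)C(C)(C)C)CC[C@]1(C)O[Si](CC)(CC)CC | intermediate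
30 | (2E)-1-bromo-3,7-dimethylocta-2,6-diene (geranyl bromide) | CC(C)=CCC/C(C)=C/CBr | starting material
31 | diethyl [(2E)-3,7-dimethylocta-2,6-dien-1-yl]phosphonate | CC(C)=CCC/C(C)=C/CP(=O)(OCC)OCC | intermediate
32 | [(2E)-1-(diethoxyphosphoryl)-3,7-dimethylocta-2,6-dien-1-yl]lithium | CC(C)=CCC/C(C)=C/C([Li])P(=O)(OCC)OCC | intermediate
33 | tert-butyl{[(2Z)-2-{(2R,3S,4S)-2-[3-(tert-butyldimethylsilyloxy)propyl]-3,4-dimethyl-4-(triethylsilyloxy)-3-[(3E,5E,7E)-4,8,12-trimethyltrideca-3,5,7,11-tetraen-1-yl]cyclohexylidene}propyl]oxy}dimethylsilane | CC(C)=CCC/C(C)=C/C=C/C(C)=C/CC[C@@]1(C)[C@H](CCCO[Si](C)(C)C(C)(C)C)/C(=C(/C)CO[Si](C)(C)C(C)(C)C)CC[C@]1(C)O[Si](CC)(CC)CC | intermediate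
34 | (2Z)-2-[(2R,3S,4S)-4-hydroxy-2-(3-hydroxypropyl)-3,4-dimethyl-3-[(3E,5E,7E)-4,8,12-trimethyltrideca-3,5,7,11-tetraen-1-yl]cyclohexylidene]propan-1-ol | CC(C)=CCC/C(C)=C/C=C/C(C)=C/CC[C@@]1(C)[C@H](CCCO)/C(=C(/C)CO)CC[C@]1(C)O | intermediate
35 | (2Z)-2-[(2R,3S,4S)-4-hydroxy-2-(3-hydroxypropyl)-3,4-dimethyl-3-[(3E,5E,7E)-4,8,12-trimethyltrideca-3,5,7,11-tetraen-1-yl]cyclohexylidene]propanal | CC(C)=CCC/C(C)=C/C=C/C(C)=C/CC[C@@]1(C)[C@H](CCCO)/C(=C(/C)C=O)CC[C@]1(C)O | target

## Step count and least certain steps

Total step count: 25. Longest linear sequence: 24 steps (steps 1–21 and 23–25, from 1 to 35); step 22 is a one-step branch that supplies 31.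

**Step 9 (key step).**
- Risk: the silyl dienol ether may be protodesilylated back to 12 by adventitious acid during the heating period, which removes the 1,5-diene before it has rearranged. A rise in temperature to compensate would bring reversible homolysis of the cyclopropane into play and erode the transfer of chirality.
- Fallback: rearrange at the ketone level, where no silyl group is at stake. It sets out from 12 and comes back at 14. Equilibrating deprotonation of 12 with KOt-Bu, then an inverse quench into cold aqueous acetic acid, protonates the extended dienolate at its α-carbon and gives the deconjugated ketone 4-[(1R,2R)-2-ethenyl-1-methylcyclopropyl]-2-methylcyclohex-3-en-1-one F1, itself a cis-dialkenylcyclopropane. Heating it in benzene gives the bicyclic ketone (9aS)-1,5-dimethyl-1,3,4,6,9,9a-hexahydro-2H-benzo[7]annulen-2-one F2. This has the same spatial arrangement at the ring fusion as 14; only the descriptor changes with the priorities. Thermodynamic enol silylation (TBSOTf, Et3N) toward the more substituted C11 returns to 14.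

**Step 3.**
- Risk: the product is formed as its dienolate, which can lose the Z geometry by rotation or be protonated at the γ-carbon to the conjugated alkylidene ketone. Coupling of a hindered trisubstituted alkenyl iodide may also be slow enough for the enolate to equilibrate toward the γ-position of 5.
- Fallback: reverse the polarity so that no enolate of the product exists. It sets out from 5 and 4 and comes back at 7. Bromination of enolate 6 with N-bromosuccinimide gives 6-bromo-3-ethoxy-2-methylcyclohex-2-en-1-one F3. Iodine–lithium exchange on 4 (t-BuLi, −78 °C) and transmetalation with ZnCl2 give, with retention, [(2Z)-4-{[tert-butyl(dimethyl)silyl]oxy}but-2-en-2-yl]zinc chloride F4. A nickel-catalysed Negishi coupling (NiCl2·glyme, a bipyridine ligand) of the two under base-free conditions gives 7.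

**Step 8.**
- Risk: enolisation may go toward C9 and give the cross-conjugated silyl dienol ether, which cannot rearrange, if equilibration through the silyloxyallyl cation is slow for this γ-branched, α-methylated enone.
- Fallback: acid-catalysed thermodynamic enol acetylation in place of soft silylation. It sets out from 12 and comes back at 15, and so at 16. Isopropenyl acetate with catalytic TsOH converts 12 into the linear dienyl acetate 4-[(1R,2R)-2-ethenyl-1-methylcyclopropyl]-2-methylcyclohexa-1,3-dien-1-yl acetate F5. This rearranges on heating as in step 9 to (9aR)-1,5-dimethyl-3,4,6,9-tetrahydro-9aH-benzo[7]annulen-2-yl acetate F6. Two equivalents of MeLi cleave the enol acetate to lithium enolate 15, which is allylated as in step 10.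

**Step 11.**
- Risk: poor facial selectivity. The axial allyl group on C11 also crowds the equatorial trajectory, so attack from the C5 face could compete and give the C10 epimer; enolisation toward C9 would return ketone.
- Fallback: thermodynamically controlled methylene transfer, then reductive opening. It sets out from 16 and comes back at 17. Dimethylsulfoxonium methylide (from (CH3)3S(O)I and NaH in DMSO) adds reversibly and closes the epoxide with the new C–C bond equatorial. This gives the spiro-epoxide (1S,9aR)-1,5-dimethyl-1-(prop-2-en-1-yl)-1,3,4,6,9,9a-hexahydrospiro[benzo[7]annulene-2,2′-oxirane] F7, with the epoxide oxygen axial on the face of C5 (C10 as in 17). LiBHEt3 opens it at the CH2 terminus to give 17.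

**Step 13.**
- Risk: poor site selectivity. The pentadienyl radical from C1–H abstraction can be oxygenated at its terminus C4 instead of at C1, giving a linear dienone, and the other allylic positions can be over-oxidised.
- Fallback: a pericyclic hydroxylation followed by a separate oxidation. It sets out from 18 and comes back at 19. Catalytic SeO2 with t-BuOOH hydroxylates C1 by an ene reaction at C3=C4 and a [2,3]-shift, giving the bis-allylic alcohol (1S,2S,9aR)-1,2,5-trimethyl-1-(prop-2-en-1-yl)-2-[(triethylsilyl)oxy]-2,3,4,6,9,9a-hexahydro-1H-benzo[7]annulen-6-ol F8 as a mixture of C1 epimers. MnO2 oxidises it to dienone 19.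

## Further compounds

F1 | step 9 | 4-[(1R,2R)-2-ethenyl-1-methylcyclopropyl]-2-methylcyclohex-3-en-1-one (both C2 epimers) | CC1C=C(CCC1=O)[C@]2(C)C[C@@H]2C=C
F2 | step 9 | (9aS)-1,5-dimethyl-1,3,4,6,9,9a-hexahydro-2H-benzo[7]annulen-2-one (both C1 epimers; ring fusion spatially as in 14) | CC1C(=O)CCC2=C(C)CC=CC[C@@H]12
F3 | step 3 | 6-bromo-3-ethoxy-2-methylcyclohex-2-en-1-one (racemic) | CCOC1=C(C)C(=O)C(Br)CC1
F4 | step 3 | [(2Z)-4-{[tert-butyl(dimethyl)silyl]oxy}but-2-en-2-yl]zinc chloride | C/C([Zn]Cl)=C/CO[Si](C)(C)C(C)(C)C
F5 | step 8 | 4-[(1R,2R)-2-ethenyl-1-methylcyclopropyl]-2-methylcyclohexa-1,3-dien-1-yl acetate | CC1=C(OC(C)=O)CCC(=C1)[C@]2(C)C[C@@H]2C=C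
F6 | step 8 | (9aR)-1,5-dimethyl-3,4,6,9-tetrahydro-9aH-benzo[7]annulen-2-yl acetate | CC1=C(OC(C)=O)CCC2=C(C)CC=CC[C@@H]12
F7 | step 11 | (1S,9aR)-1,5-dimethyl-1-(prop-2-en-1-yl)-1,3,4,6,9,9a-hexahydrospiro[benzo[7]annulene-2,2′-oxirane], epoxide oxygen on the face of C5 (C10 as in 17) | C=CC[C@@]1(C)[C@@H]2CC=CCC(C)=C2CC[C@]1(C3)O3
F8 | step 13 | (1S,2S,9aR)-1,2,5-trimethyl-1-(prop-2-en-1-yl)-2-[(triethylsilyl)oxy]-2,3,4,6,9,9a-hexahydro-1H-benzo[7]annulen-6-ol (both epimers at the new carbinol) | C=CC[C@@]1(C)[C@@H]2CC=CC(O)C(C)=C2CC[C@]1(C)O[Si](CC)(CC)CC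
A1 | alternative 1 | (6S,7S,8S)-6-(3-{[tert-butyl(dimethyl)silyl]oxy}propyl)-7-ethenyl-7,8-dimethyl-1,4-dioxaspiro[4.5]decan-8-ol | C=C[C@@]1(C)[C@H](CCCO[Si](C)(C)C(C)(C)C)C2(OCCO2)CC[C@]1(C)O
A2 | alternative 2 | (6S,7S)-6-(3-{[tert-butyl(dimethyl)silyl]oxy}propyl)-7-methyl-7-(prop-2-en-1-yl)-1,4-dioxaspiro[4.5]decan-8-one | C=CC[C@@]1(C)[C@H](CCCO[Si](C)(C)C(C)(C)C)C2(CCC1=O)OCCO2
A3 | alternative 3 | (2S,3R,4Z)-3-(3-{[tert-butyl(dimethyl)silyl]oxy}propyl)-4-(1-{[tert-butyl(dimethyl)silyl]oxy}propan-2-ylidene)-2-{3-[(4-methoxyphenyl)methoxy]propyl}-2-methylcyclohexan-1-one | COc1ccc(COCCC[C@@]2(C)[C@H](CCCO[Si](C)(C)C(C)(C)C)/C(=C(/C)CO[Si](C)(C)C(C)(C)C)CCC2=O)cc1
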